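**Retrosynthetic overview**
1. Feature: ring B (C5–C10) has the trans C5–C10 fusion, the quaternary C10 methyl (C20) and the C9 stereocentre next to an oxidisable C8. It is cut at C5–C10 and C8–C9 into a C5=C6–C7=C8 1‑silyloxydiene and a C9=C10 (E)‑3‑methyl‑2‑enoate joined by the C1–C4 chain, so one intramolecular Diels–Alder step closes ring B (cycloadduct) and ring A (tether ring) together.
2. The acyclic triene carries C3 (S) and quaternary C4 (R) from a Noyori reduction and two Fráter–Seebach alkylations; the enoate comes from a Horner–Wadsworth–Emmons reaction, the diene from cross‑metathesis to an enal and silyl dienol ether formation.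
3. O3 and C19 stay acyclic in the cycloaddition (C3 silyl ether, C19 tert‑butyl ester): a 1,3‑dioxane across O3/C19 would keep C2 equatorial on the dioxane and so hold O3 axial and C19 equatorial in the tether chair, which is the wrong π‑face.
4. After ring formation: C6=C7 hydrogenation, C11 ester to vinyl, B‑alkyl Suzuki coupling to the 13E side chain, C8 silyl ether to ketone to C17 methylene, then C19 ester to aldehyde, C3 acetate and C15 deprotection.

Key step: step 11

Remark: ring compounds are named with labdane numbering in the normal labdane series (5α‑H, 9α‑H, 10β‑CH3; C18 = 4α‑methyl, C19 = 4β‑carbon, C11 = carbon on C9, C17 = carbon on C8, β = the face of C20); a "nor" name marks side‑chain carbons not yet present.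

Step 1
Reactants: 1 methyl levulinate
Product: 2 methyl 3-(2-methyl-1,3-dioxolan-2-yl)propanoate
Conditions: HOCH2CH2OH, TsOH·H2O (cat.), PhMe, reflux, azeotropic removal of water
Reagents that add atoms: ethylene glycol, OCCO
Why: Acid‑catalysed ketalisation masks the future C10 ketone against the enolate chemistry that follows.

Step 2
Reactants: 2 methyl 3-(2-methyl-1,3-dioxolan-2-yl)propanoate; 3 tert-butyl acetate
Product: 5 tert-butyl 5-(2-methyl-1,3-dioxolan-2-yl)-3-oxopentanoate, via lithium enolate of tert-butyl acetate 4 (not isolated)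
Conditions: LiN(i-Pr)2 (2.3 equiv), 3 (2.3 equiv), THF, −78 °C; then 2, −78 to −30 °C; aq. NH4Cl
Reagents that add atoms: none
Why: Crossed Claisen condensation; the excess lithium enolate adds to the methyl ester and then deprotonates the β‑keto ester formed, which drives the reaction.

Step 3
Reactants: 5 tert-butyl 5-(2-methyl-1,3-dioxolan-2-yl)-3-oxopentanoate
Product: 6 tert-butyl (3S)-3-hydroxy-5-(2-methyl-1,3-dioxolan-2-yl)pentanoate
Conditions: H2 (50 atm), [RuCl2((S)-BINAP)]2·NEt3 (0.5 mol %), MeOH, 50 °C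
Reagents that add atoms: none
Why: Noyori asymmetric hydrogenation of a β‑keto ester; the (S)‑BINAP catalyst reduces the ester‑chelated ketone from one face and sets C3 as S (the future 3β oxygen), and the acid‑free precatalyst should spare the ketal.

Step 4
Reactants: 6 tert-butyl (3S)-3-hydroxy-5-(2-methyl-1,3-dioxolan-2-yl)pentanoate; 7 allyl bromide
Product: 9 tert-butyl (2S,3S)-3-hydroxy-5-(2-methyl-1,3-dioxolan-2-yl)-2-(prop-2-en-1-yl)pentanoate, via dilithium alkoxide enolate 8 (not isolated)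
Conditions: LiN(i-Pr)2 (2.2 equiv), THF, −78 to −20 °C; then 7, DMPU, −78 to −20 °C; aq. NH4Cl
Reagents that add atoms: none
Why: Fráter–Seebach alkylation; the chelated dianion takes allyl bromide on the face anti to the C3 side chain, which sets the 2,3‑anti relationship (2S).

Step 5
Reactants: 9 tert-butyl (2S,3S)-3-hydroxy-5-(2-methyl-1,3-dioxolan-2-yl)-2-(prop-2-en-1-yl)pentanoate
Product: 11 tert-butyl (2R,3S)-3-hydroxy-2-methyl-5-(2-methyl-1,3-dioxolan-2-yl)-2-(prop-2-en-1-yl)pentanoate, via dilithium alkoxide enolate 10 (not isolated)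
Conditions: LiN(i-Pr)2 (2.5 equiv), THF, −78 to 0 °C; then MeI, DMPU, −78 to −10 °C; aq. NH4Cl
Reagents that add atoms: iodomethane, CI
Why: Second Fráter–Seebach alkylation; the re‑formed chelated dianion takes methyl iodide on the same face as before, so the methyl (C18) ends anti and the allyl group (C5–C7) syn to the C3 oxygen, fixing quaternary C4 as R.

Step 6
Reactants: 11 tert-butyl (2R,3S)-3-hydroxy-2-methyl-5-(2-methyl-1,3-dioxolan-2-yl)-2-(prop-2-en-1-yl)pentanoate
Product: 12 tert-butyl (2R,3S)-3-[(tert-butyldimethylsilyl)oxy]-2-methyl-5-(2-methyl-1,3-dioxolan-2-yl)-2-(prop-2-en-1-yl)pentanoate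
Conditions: TBSOTf, 2,6-lutidine, CH2Cl2, −78 to 0 °C
Reagents that add atoms: tert-butyldimethylsilyl trifluoromethanesulfonate, CC(C)(C)[Si](C)(C)OS(=O)(=O)C(F)(F)F
Why: Silyl ether protection of the hindered secondary alcohol with the silyl triflate at low temperature, where ketal and tert‑butyl ester are left alone.

Step 7
Reactants: 12 tert-butyl (2R,3S)-3-[(tert-butyldimethylsilyl)oxy]-2-methyl-5-(2-methyl-1,3-dioxolan-2-yl)-2-(prop-2-en-1-yl)pentanoate
Product: 13 tert-butyl (2R,3S)-3-[(tert-butyldimethylsilyl)oxy]-2-methyl-6-oxo-2-(prop-2-en-1-yl)heptanoate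
Conditions: PPTS (cat.), acetone/H2O, 55 °C
Reagents that add atoms: water, O
Why: Mild acid‑catalysed ketal hydrolysis frees the methyl ketone without cleaving the TBS ether or the tert‑butyl ester.

Step 8
Reactants: 13 tert-butyl (2R,3S)-3-[(tert-butyldimethylsilyl)oxy]-2-methyl-6-oxo-2-(prop-2-en-1-yl)heptanoate; 14 trimethyl phosphonoacetate
Product: 16 8-tert-butyl 1-methyl (2E,6S,7R)-6-[(tert-butyldimethylsilyl)oxy]-3,7-dimethyl-7-(prop-2-en-1-yl)oct-2-enedioate, via sodium phosphonate anion 15 (not isolated)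
Conditions: NaH, 14, THF, 0 °C; then 13, 0 to 50 °C; chromatographic removal of the Z isomer
Reagents that add atoms: none
Why: Horner–Wadsworth–Emmons olefination of the methyl ketone gives the trisubstituted enoate (C9=C10), the E isomer with the ester trans to the larger CH2 group being expected to predominate.

Step 9
Reactants: 16 8-tert-butyl 1-methyl (2E,6S,7R)-6-[(tert-butyldimethylsilyl)oxy]-3,7-dimethyl-7-(prop-2-en-1-yl)oct-2-enedioate; 17 (E)-but-2-enal
Product: 18 8-tert-butyl 1-methyl (2E,6S,7R)-6-[(tert-butyldimethylsilyl)oxy]-3,7-dimethyl-7-[(2E)-4-oxobut-2-en-1-yl]oct-2-enedioate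
Conditions: 17 (5 equiv), second-generation Hoveyda–Grubbs catalyst RuCl2(=CH-C6H4-2-O-i-Pr)(H2IMes) (5 mol %), CH2Cl2, 40 °C
Reagents that add atoms: none
Why: Olefin cross‑metathesis of the terminal allyl group with crotonaldehyde should give the E‑enal (C5–C8) directly, the trisubstituted enoate being inert to the catalyst.

Step 10
Reactants: 18 8-tert-butyl 1-methyl (2E,6S,7R)-6-[(tert-butyldimethylsilyl)oxy]-3,7-dimethyl-7-[(2E)-4-oxobut-2-en-1-yl]oct-2-enedioate
Product: 19 8-tert-butyl 1-methyl (2E,6S,7R)-6-[(tert-butyldimethylsilyl)oxy]-3,7-dimethyl-7-[(1E,3E)-4-[(triethylsilyl)oxy]buta-1,3-dien-1-yl]oct-2-enedioate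
Conditions: Et3SiOTf, Et3N, Et2O, −78 to 0 °C; aq. NaHCO3; filtration through Et3N-deactivated silica
Reagents that add atoms: triethylsilyl trifluoromethanesulfonate, CC[Si](CC)(CC)OS(=O)(=O)C(F)(F)F
Why: Silyl dienol ether formation by O‑silylation of the enal and loss of a γ‑hydrogen from C5; the s‑trans enal should give the E enol ether (C7=C8) and the bulky quaternary C4 the E C5=C6 alkene.

Step 11
Reactants: 19 8-tert-butyl 1-methyl (2E,6S,7R)-6-[(tert-butyldimethylsilyl)oxy]-3,7-dimethyl-7-[(1E,3E)-4-[(triethylsilyl)oxy]buta-1,3-dien-1-yl]oct-2-enedioate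
Product: 20 19-tert-butyl 11-methyl 3β-[(tert-butyldimethylsilyl)oxy]-8β-[(triethylsilyl)oxy]-12,13,14,15,16,17-hexanorlabd-6-ene-11,19-dioate (trans-fused; 4α-CH3, 5α-H, 9α-H, 10β-CH3)
Conditions: PhMe (0.01 M), BHT (0.1 equiv), Et3N (0.1 equiv), sealed tube, 170 °C; chromatographic removal of minor isomers
Reagents that add atoms: none
Why: Concerted thermal [4+2] cycloaddition, an intramolecular Diels–Alder reaction of a 1,7,9‑decatrienoate (a known reaction type), in which the large HOMO coefficient at C5 of the 1‑silyloxydiene meets the large LUMO coefficient at C10 of the enoate, so tether and electronics both call for C5–C10 and C8–C9 bonding. Ring B closes as the cycloadduct itself, suprafacially on both partners, and ring A closes as the six‑membered C1–C4 tether ring in a chair‑like array. The E‑enoate geometry transfers to C9/C10 (9β‑CO2Me cis to 10β‑CH3), the E,E‑diene geometry to C5/C8 (8β‑OSiEt3 cis to the C5–C4 bond), and the ester‑endo, tether‑anti transition state gives the trans C5–C10 fusion (5α‑H). The π‑face is chosen by C3 and C4: the favoured tether chair keeps the C3 silyloxy group equatorial and places the planar tert‑butoxycarbonyl group, not the methyl group, in the axial site that faces the incoming C10 methyl. The step needs endo/exo and π‑facial selectivity; both rest on modest preferences, so the cis‑fused and wrong‑face adducts are expected as minor products. C4 is quaternary, which rules out 1,5‑hydrogen shifts of the diene and favours the folded conformer.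

Step 12
Reactants: 20 19-tert-butyl 11-methyl 3β-[(tert-butyldimethylsilyl)oxy]-8β-[(triethylsilyl)oxy]-12,13,14,15,16,17-hexanorlabd-6-ene-11,19-dioate
Product: 21 19-tert-butyl 11-methyl 3β-[(tert-butyldimethylsilyl)oxy]-8β-[(triethylsilyl)oxy]-12,13,14,15,16,17-hexanorlabdane-11,19-dioate
Conditions: H2 (1 atm), 10% Pd/C, EtOAc, rt
Reagents that add atoms: none
Why: Heterogeneous catalytic hydrogenation saturates the only alkene (C6=C7); no stereocentre is formed.

Step 13
Reactants: 21 19-tert-butyl 11-methyl 3β-[(tert-butyldimethylsilyl)oxy]-8β-[(triethylsilyl)oxy]-12,13,14,15,16,17-hexanorlabdane-11,19-dioate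
Product: 22 tert-butyl 3β-[(tert-butyldimethylsilyl)oxy]-11-hydroxy-8β-[(triethylsilyl)oxy]-12,13,14,15,16,17-hexanorlabdan-19-oate
Conditions: i-Bu2AlH (2.5 equiv), CH2Cl2, −78 to −40 °C; aq. potassium sodium tartrate
Reagents that add atoms: none
Why: Chemoselective hydride reduction of an ester; the methyl ester on C9 should be reduced to the primary alcohol while the axial tert‑butyl ester on quaternary C4 is too hindered to react at low temperature.

Step 14
Reactants: 22 tert-butyl 3β-[(tert-butyldimethylsilyl)oxy]-11-hydroxy-8β-[(triethylsilyl)oxy]-12,13,14,15,16,17-hexanorlabdan-19-oate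
Product: 23 tert-butyl 3β-[(tert-butyldimethylsilyl)oxy]-11-oxo-8β-[(triethylsilyl)oxy]-12,13,14,15,16,17-hexanorlabdan-19-oate
Conditions: Dess–Martin periodinane, NaHCO3, CH2Cl2, 0 °C to rt
Reagents that add atoms: none
Why: Dess–Martin oxidation of the primary alcohol to the aldehyde under buffered conditions that should not epimerise C9.

Step 15
Reactants: 23 tert-butyl 3β-[(tert-butyldimethylsilyl)oxy]-11-oxo-8β-[(triethylsilyl)oxy]-12,13,14,15,16,17-hexanorlabdan-19-oate
Product: 24 tert-butyl 3β-[(tert-butyldimethylsilyl)oxy]-8β-[(triethylsilyl)oxy]-13,14,15,16,17-pentanorlabd-11-en-19-oate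
Conditions: Ph3PCH3Br, KN(SiMe3)2, THF, 0 °C; then 23, −78 to 0 °C
Reagents that add atoms: methyltriphenylphosphonium bromide, C[P+](c1ccccc1)(c1ccccc1)c1ccccc1.[Br-]
Why: Wittig methylenation with the salt‑free ylide at low temperature should convert the aldehyde into the C11=C12 vinyl group faster than the ylide can enolise it, so C9 and the β‑silyloxy group are kept.

Step 16
Reactants: 25 but-2-yn-1-ol
Product: 26 1-[(but-2-yn-1-yloxy)methyl]-4-methoxybenzene
Conditions: NaH, 4-MeOC6H4CH2Cl, n-Bu4NI (cat.), THF/DMF, 0 °C to rt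
Reagents that add atoms: 4-methoxybenzyl chloride, COc1ccc(CCl)cc1
Why: Williamson ether synthesis protects the future C15 alcohol as its 4‑methoxybenzyl (PMB) ether.

Step 17
Reactants: 26 1-[(but-2-yn-1-yloxy)methyl]-4-methoxybenzene
Product: 28 1-({[(2E)-3-iodobut-2-en-1-yl]oxy}methyl)-4-methoxybenzene, via alkenylzirconocene chloride 27 (not isolated)
Conditions: Cp2Zr(H)Cl (2 equiv), THF, rt to 50 °C; then I2, 0 °C
Reagents that add atoms: iodine, II
Why: Hydrozirconation adds H and Zr syn across the alkyne, the excess reagent equilibrating zirconium onto the less hindered methyl‑bearing carbon, and iodinolysis with retention should give the E vinyl iodide (C13–C16).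

Step 18
Reactants: 24 tert-butyl 3β-[(tert-butyldimethylsilyl)oxy]-8β-[(triethylsilyl)oxy]-13,14,15,16,17-pentanorlabd-11-en-19-oate; 28 1-({[(2E)-3-iodobut-2-en-1-yl]oxy}methyl)-4-methoxybenzene
Product: 30 tert-butyl 3β-[(tert-butyldimethylsilyl)oxy]-15-[(4-methoxybenzyl)oxy]-8β-[(triethylsilyl)oxy]-17-norlabd-13E-en-19-oate, via B-alkyl-9-BBN borane 29 (not isolated)
Conditions: 9-BBN-H (dimer), THF, rt; then 28, PdCl2(dppf) (5 mol %), AsPh3, Cs2CO3, DMF/H2O, rt
Reagents that add atoms: none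
Why: Anti‑Markovnikov hydroboration of the terminal alkene followed by B‑alkyl Suzuki–Miyaura coupling, which retains the vinyl iodide geometry, joins C12 to C13 and installs the 13E side chain.

Step 19
Reactants: 30 tert-butyl 3β-[(tert-butyldimethylsilyl)oxy]-15-[(4-methoxybenzyl)oxy]-8β-[(triethylsilyl)oxy]-17-norlabd-13E-en-19-oate
Product: 31 tert-butyl 3β-[(tert-butyldimethylsilyl)oxy]-8β-hydroxy-15-[(4-methoxybenzyl)oxy]-17-norlabd-13E-en-19-oate
Conditions: HF·pyridine, pyridine, THF, 0 °C to rt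
Reagents that add atoms: none
Why: Selective desilylation; buffered HF·pyridine should cleave the triethylsilyl ether much faster than the hindered tert‑butyldimethylsilyl ether, and the PMB ether and tert‑butyl ester are inert.

Step 20
Reactants: 31 tert-butyl 3β-[(tert-butyldimethylsilyl)oxy]-8β-hydroxy-15-[(4-methoxybenzyl)oxy]-17-norlabd-13E-en-19-oate
Product: 32 tert-butyl 3β-[(tert-butyldimethylsilyl)oxy]-15-[(4-methoxybenzyl)oxy]-8-oxo-17-norlabd-13E-en-19-oate
Conditions: Dess–Martin periodinane, NaHCO3, CH2Cl2, rt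
Reagents that add atoms: none
Why: Dess–Martin oxidation of the secondary alcohol gives the C8 ketone and removes the C8 stereocentre as planned.

Step 21
Reactants: 32 tert-butyl 3β-[(tert-butyldimethylsilyl)oxy]-15-[(4-methoxybenzyl)oxy]-8-oxo-17-norlabd-13E-en-19-oate
Product: 33 tert-butyl 3β-[(tert-butyldimethylsilyl)oxy]-15-[(4-methoxybenzyl)oxy]labda-8(17),13E-dien-19-oate
Conditions: Ph3PCH3Br, KOt-Bu, PhMe, 80 °C
Reagents that add atoms: methyltriphenylphosphonium bromide, C[P+](c1ccccc1)(c1ccccc1)c1ccccc1.[Br-]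
Why: Wittig methylenation of the hindered ketone installs C17; the equatorial 9β side chain is the more stable configuration, so any enolisation should not change C9.

Step 22
Reactants: 33 tert-butyl 3β-[(tert-butyldimethylsilyl)oxy]-15-[(4-methoxybenzyl)oxy]labda-8(17),13E-dien-19-oate
Product: 34 3β-[(tert-butyldimethylsilyl)oxy]-15-[(4-methoxybenzyl)oxy]labda-8(17),13E-dien-19-ol
Conditions: LiAlH4, THF, reflux; H2O, aq. NaOH work-up
Reagents that add atoms: none
Why: Hydride reduction of the hindered tert‑butyl ester to the neopentyl primary alcohol at reflux; silyl ether, PMB ether and alkenes are inert.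

Step 23
Reactants: 34 3β-[(tert-butyldimethylsilyl)oxy]-15-[(4-methoxybenzyl)oxy]labda-8(17),13E-dien-19-ol
Product: 35 3β-[(tert-butyldimethylsilyl)oxy]-15-[(4-methoxybenzyl)oxy]labda-8(17),13E-dien-19-al
Conditions: Dess–Martin periodinane, pyridine, CH2Cl2, rt
Reagents that add atoms: none
Why: Dess–Martin oxidation gives the C19 aldehyde, which has no α‑hydrogen and cannot epimerise.

Step 24
Reactants: 35 3β-[(tert-butyldimethylsilyl)oxy]-15-[(4-methoxybenzyl)oxy]labda-8(17),13E-dien-19-al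
Product: 36 3β-hydroxy-15-[(4-methoxybenzyl)oxy]labda-8(17),13E-dien-19-al
Conditions: HF·pyridine, THF, rt to 40 °C
Reagents that add atoms: none
Why: Fluoride‑mediated silyl ether cleavage under non‑basic conditions should avoid retro‑aldol cleavage of the β‑hydroxy aldehyde and leave the PMB ether.

Step 25
Reactants: 36 3β-hydroxy-15-[(4-methoxybenzyl)oxy]labda-8(17),13E-dien-19-al
Product: 37 3β-acetoxy-15-[(4-methoxybenzyl)oxy]labda-8(17),13E-dien-19-al
Conditions: Ac2O, pyridine, DMAP (cat.), CH2Cl2, rt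
Reagents that add atoms: acetic anhydride, CC(=O)OC(C)=O
Why: DMAP‑catalysed acetylation of the equatorial C3 alcohol; C4 has no hydrogen, so the β‑acetoxy aldehyde cannot eliminate.

Step 26
Reactants: 37 3β-acetoxy-15-[(4-methoxybenzyl)oxy]labda-8(17),13E-dien-19-al
Product: 38 3β-acetoxy-15-hydroxylabda-8(17),13E-dien-19-al (target, CNP0185120.1)
Conditions: DDQ, CH2Cl2/pH 7 phosphate buffer, 0 °C
Reagents that add atoms: none
Why: Oxidative PMB ether cleavage with DDQ should free the C15 alcohol without touching the acetate, the aldehyde or the alkenes.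

**Compound list**
1 | methyl levulinate | COC(=O)CCC(C)=O | starting material
2 | methyl 3-(2-methyl-1,3-dioxolan-2-yl)propanoate | COC(=O)CCC1(C)OCCO1 | intermediate
3 | tert-butyl acetate | CC(=O)OC(C)(C)C | starting material
4 | lithium enolate of tert-butyl acetate (not isolated) | C=C(O[Li])OC(C)(C)C | intermediate
5 | tert-butyl 5-(2-methyl-1,3-dioxolan-2-yl)-3-oxopentanoate | CC(C)(C)OC(=O)CC(=O)CCC1(C)OCCO1 | intermediate
6 | tert-butyl (3S)-3-hydroxy-5-(2-methyl-1,3-dioxolan-2-yl)pentanoate | CC(C)(C)OC(=O)C[C@@H](O)CCC1(C)OCCO1 | intermediate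
7 | allyl bromide | C=CCBr | starting material
8 | dilithium alkoxide enolate of 6 (not isolated) | [Li]O/C(OC(C)(C)C)=C\[C@@H](O[Li])CCC1(C)OCCO1 | intermediate
9 | tert-butyl (2S,3S)-3-hydroxy-5-(2-methyl-1,3-dioxolan-2-yl)-2-(prop-2-en-1-yl)pentanoate | CC(C)(C)OC(=O)[C@@H](CC=C)[C@@H](O)CCC1(C)OCCO1 | intermediate
10 | dilithium alkoxide enolate of 9 (not isolated) | [Li]O/C(OC(C)(C)C)=C(CC=C)\[C@@H](O[Li])CCC1(C)OCCO1 | intermediate
11 | tert-butyl (2R,3S)-3-hydroxy-2-methyl-5-(2-methyl-1,3-dioxolan-2-yl)-2-(prop-2-en-1-yl)pentanoate | CC(C)(C)OC(=O)[C@](C)(CC=C)[C@@H](O)CCC1(C)OCCO1 | intermediate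
12 | tert-butyl (2R,3S)-3-[(tert-butyldimethylsilyl)oxy]-2-methyl-5-(2-methyl-1,3-dioxolan-2-yl)-2-(prop-2-en-1-yl)pentanoate | CC(C)(C)OC(=O)[C@](C)(CC=C)[C@@H](O[Si](C)(C)C(C)(C)C)CCC1(C)OCCO1 | intermediate
13 | tert-butyl (2R,3S)-3-[(tert-butyldimethylsilyl)oxy]-2-methyl-6-oxo-2-(prop-2-en-1-yl)heptanoate | CC(C)(C)OC(=O)[C@](C)(CC=C)[C@@H](O[Si](C)(C)C(C)(C)C)CCC(C)=O | intermediate
14 | trimethyl phosphonoacetate | COC(=O)CP(=O)(OC)OC | starting material
15 | sodium salt of trimethyl phosphonoacetate (not isolated) | COC(=O)[CH-]P(=O)(OC)OC.[Na+] | intermediate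
16 | 8-tert-butyl 1-methyl (2E,6S,7R)-6-[(tert-butyldimethylsilyl)oxy]-3,7-dimethyl-7-(prop-2-en-1-yl)oct-2-enedioate | CC(C)(C)OC(=O)[C@](C)(CC=C)[C@@H](O[Si](C)(C)C(C)(C)C)CC/C(C)=C/C(=O)OC | intermediate
17 | (E)-but-2-enal (crotonaldehyde) | C/C=C/C=O | starting material
18 | 8-tert-butyl 1-methyl (2E,6S,7R)-6-[(tert-butyldimethylsilyl)oxy]-3,7-dimethyl-7-[(2E)-4-oxobut-2-en-1-yl]oct-2-enedioate | CC(C)(C)OC(=O)[C@](C)(C/C=C/C=O)[C@@H](O[Si](C)(C)C(C)(C)C)CC/C(C)=C/C(=O)OC | intermediate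
19 | 8-tert-butyl 1-methyl (2E,6S,7R)-6-[(tert-butyldimethylsilyl)oxy]-3,7-dimethyl-7-[(1E,3E)-4-[(triethylsilyl)oxy]buta-1,3-dien-1-yl]oct-2-enedioate (Diels–Alder precursor) | CC(C)(C)OC(=O)[C@](C)(/C=C/C=C/O[Si](CC)(CC)CC)[C@@H](O[Si](C)(C)C(C)(C)C)CC/C(C)=C/C(=O)OC | intermediate
20 | 19-tert-butyl 11-methyl 3β-[(tert-butyldimethylsilyl)oxy]-8β-[(triethylsilyl)oxy]-12,13,14,15,16,17-hexanorlabd-6-ene-11,19-dioate (Diels–Alder adduct) | CC[Si](CC)(CC)O[C@H]1C=C[C@H]2[C@@](C)(C(=O)OC(C)(C)C)[C@@H](O[Si](C)(C)C(C)(C)C)CC[C@]2(C)[C@H]1C(=O)OC | intermediate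
21 | 19-tert-butyl 11-methyl 3β-[(tert-butyldimethylsilyl)oxy]-8β-[(triethylsilyl)oxy]-12,13,14,15,16,17-hexanorlabdane-11,19-dioate | CC[Si](CC)(CC)O[C@H]1CC[C@H]2[C@@](C)(C(=O)OC(C)(C)C)[C@@H](O[Si](C)(C)C(C)(C)C)CC[C@]2(C)[C@H]1C(=O)OC | intermediate
22 | tert-butyl 3β-[(tert-butyldimethylsilyl)oxy]-11-hydroxy-8β-[(triethylsilyl)oxy]-12,13,14,15,16,17-hexanorlabdan-19-oate | CC[Si](CC)(CC)O[C@H]1CC[C@H]2[C@@](C)(C(=O)OC(C)(C)C)[C@@H](O[Si](C)(C)C(C)(C)C)CC[C@]2(C)[C@H]1CO | intermediate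
23 | tert-butyl 3β-[(tert-butyldimethylsilyl)oxy]-11-oxo-8β-[(triethylsilyl)oxy]-12,13,14,15,16,17-hexanorlabdan-19-oate | CC[Si](CC)(CC)O[C@H]1CC[C@H]2[C@@](C)(C(=O)OC(C)(C)C)[C@@H](O[Si](C)(C)C(C)(C)C)CC[C@]2(C)[C@H]1C=O | intermediate
24 | tert-butyl 3β-[(tert-butyldimethylsilyl)oxy]-8β-[(triethylsilyl)oxy]-13,14,15,16,17-pentanorlabd-11-en-19-oate | CC[Si](CC)(CC)O[C@H]1CC[C@H]2[C@@](C)(C(=O)OC(C)(C)C)[C@@H](O[Si](C)(C)C(C)(C)C)CC[C@]2(C)[C@H]1C=C | intermediate
25 | but-2-yn-1-ol | CC#CCO | starting material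
26 | 1-[(but-2-yn-1-yloxy)methyl]-4-methoxybenzene | CC#CCOCc1ccc(OC)cc1 | intermediate
27 | chloro[(2E)-4-[(4-methoxybenzyl)oxy]but-2-en-2-yl]zirconocene (not isolated) | COc1ccc(COC/C=C(C)/[Zr](Cl)(C2C=CC=C2)C2C=CC=C2)cc1 | intermediate
28 | 1-({[(2E)-3-iodobut-2-en-1-yl]oxy}methyl)-4-methoxybenzene | COc1ccc(COC/C=C(C)/I)cc1 | intermediate
29 | tert-butyl 12-(9-borabicyclo[3.3.1]nonan-9-yl)-3β-[(tert-butyldimethylsilyl)oxy]-8β-[(triethylsilyl)oxy]-13,14,15,16,17-pentanorlabdan-19-oate (not isolated) | CC[Si](CC)(CC)O[C@H]1CC[C@H]2[C@@](C)(C(=O)OC(C)(C)C)[C@@H](O[Si](C)(C)C(C)(C)C)CC[C@]2(C)[C@H]1CCB3C4CCCC3CCC4 | intermediate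
30 | tert-butyl 3β-[(tert-butyldimethylsilyl)oxy]-15-[(4-methoxybenzyl)oxy]-8β-[(triethylsilyl)oxy]-17-norlabd-13E-en-19-oate | CC[Si](CC)(CC)O[C@H]1CC[C@H]2[C@@](C)(C(=O)OC(C)(C)C)[C@@H](O[Si](C)(C)C(C)(C)C)CC[C@]2(C)[C@H]1CC/C(C)=C/COCc3ccc(OC)cc3 | intermediate
31 | tert-butyl 3β-[(tert-butyldimethylsilyl)oxy]-8β-hydroxy-15-[(4-methoxybenzyl)oxy]-17-norlabd-13E-en-19-oate | O[C@H]1CC[C@H]2[C@@](C)(C(=O)OC(C)(C)C)[C@@H](O[Si](C)(C)C(C)(C)C)CC[C@]2(C)[C@H]1CC/C(C)=C/COCc3ccc(OC)cc3 | intermediate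
32 | tert-butyl 3β-[(tert-butyldimethylsilyl)oxy]-15-[(4-methoxybenzyl)oxy]-8-oxo-17-norlabd-13E-en-19-oate | O=C1CC[C@H]2[C@@](C)(C(=O)OC(C)(C)C)[C@@H](O[Si](C)(C)C(C)(C)C)CC[C@]2(C)[C@H]1CC/C(C)=C/COCc3ccc(OC)cc3 | intermediate
33 | tert-butyl 3β-[(tert-butyldimethylsilyl)oxy]-15-[(4-methoxybenzyl)oxy]labda-8(17),13E-dien-19-oate | C=C1CC[C@H]2[C@@](C)(C(=O)OC(C)(C)C)[C@@H](O[Si](C)(C)C(C)(C)C)CC[C@]2(C)[C@H]1CC/C(C)=C/COCc3ccc(OC)cc3 | intermediate
34 | 3β-[(tert-butyldimethylsilyl)oxy]-15-[(4-methoxybenzyl)oxy]labda-8(17),13E-dien-19-ol | C=C1CC[C@H]2[C@@](C)(CO)[C@@H](O[Si](C)(C)C(C)(C)C)CC[C@]2(C)[C@H]1CC/C(C)=C/COCc3ccc(OC)cc3 | intermediate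
35 | 3β-[(tert-butyldimethylsilyl)oxy]-15-[(4-methoxybenzyl)oxy]labda-8(17),13E-dien-19-al | C=C1CC[C@H]2[C@@](C)(C=O)[C@@H](O[Si](C)(C)C(C)(C)C)CC[C@]2(C)[C@H]1CC/C(C)=C/COCc3ccc(OC)cc3 | intermediate
36 | 3β-hydroxy-15-[(4-methoxybenzyl)oxy]labda-8(17),13E-dien-19-al | C=C1CC[C@H]2[C@@](C)(C=O)[C@@H](O)CC[C@]2(C)[C@H]1CC/C(C)=C/COCc3ccc(OC)cc3 | intermediate
37 | 3β-acetoxy-15-[(4-methoxybenzyl)oxy]labda-8(17),13E-dien-19-al | C=C1CC[C@H]2[C@@](C)(C=O)[C@@H](OC(C)=O)CC[C@]2(C)[C@H]1CC/C(C)=C/COCc3ccc(OC)cc3 | intermediate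
38 | 3β-acetoxy-15-hydroxylabda-8(17),13E-dien-19-al (CNP0185120.1) | C=C1CC[C@H]2[C@@](C)(C=O)[C@@H](OC(C)=O)CC[C@]2(C)[C@H]1CC/C(C)=C/CO | target

**Step count**
Total: 26 steps. Longest linear sequence: 24 steps (steps 1–15 and 18–26); the vinyl iodide 28 takes 2 steps (16–17).

**Three steps most likely to fail**

1. Step 11. At 170 °C the ester‑endo preference and the tether‑chair preference may be too small, so that cis‑fused and wrong‑face cycloadducts form beside 20. The trisubstituted enoate may also react so slowly that the silyl dienol ether is lost by desilylation first. Fallback, setting out from 19: i‑Bu2AlH at −78 °C should reduce only the enoate to the E allylic alcohol F1 (tert‑butyl ester and dienol ether kept). MnO2 in CH2Cl2 then gives the E enal, the trienal F2. This more reactive dienophile should cyclise at about 80–110 °C, where endo and facial discrimination are larger, to the Δ6 C11‑aldehyde adduct F3. Hydrogenation of F3 (H2, Pd/C, EtOAc) gives 23, where the fallback returns to the route; steps 12–14 are then not needed.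

2. Step 10. γ‑Deprotonation at the neopentyl C5 position may be incomplete, the enol ether may form partly with Z geometry at C7=C8, or the silyl dienol ether may hydrolyse on isolation. Fallback, setting out from 18: Ac2O, Et3N and DMAP should give the bench‑stable (5E,7E) dienyl acetate F4. Thermal intramolecular Diels–Alder reaction (PhMe, about 180 °C) then gives the 8β‑acetoxy adduct F5. Hydrogenation over PtO2, chosen to avoid allylic hydrogenolysis, gives the saturated acetate F6. NH3 in MeOH removes the acetate to give the 8β‑alcohol F7, and Et3SiOTf with 2,6‑lutidine silylates it to 21, where the fallback returns to the route.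

3. Step 15. The basic ylide may deprotonate the hindered β‑silyloxy aldehyde, leading to epimerisation at C9 or β‑elimination of triethylsilanolate in place of olefination. Fallback, setting out from 23 (Peterson olefination): Me3SiCH2MgCl with CeCl3 in THF at −78 °C, a weakly basic organocerium addition, gives the β‑hydroxysilane F8 as a mixture of C11 epimers. KH in THF then effects syn elimination of both epimers to 24, where the fallback returns to the route.

**Further compounds**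
F1 | step 11 | tert-butyl (2R,3S,6E)-3-[(tert-butyldimethylsilyl)oxy]-8-hydroxy-2,6-dimethyl-2-[(1E,3E)-4-[(triethylsilyl)oxy]buta-1,3-dien-1-yl]oct-6-enoate | CC(C)(C)OC(=O)[C@](C)(/C=C/C=C/O[Si](CC)(CC)CC)[C@@H](O[Si](C)(C)C(C)(C)C)CC/C(C)=C/CO
F2 | step 11 | tert-butyl (2R,3S,6E)-3-[(tert-butyldimethylsilyl)oxy]-2,6-dimethyl-8-oxo-2-[(1E,3E)-4-[(triethylsilyl)oxy]buta-1,3-dien-1-yl]oct-6-enoate | CC(C)(C)OC(=O)[C@](C)(/C=C/C=C/O[Si](CC)(CC)CC)[C@@H](O[Si](C)(C)C(C)(C)C)CC/C(C)=C/C=O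
F3 | step 11 | tert-butyl 3β-[(tert-butyldimethylsilyl)oxy]-11-oxo-8β-[(triethylsilyl)oxy]-12,13,14,15,16,17-hexanorlabd-6-en-19-oate | CC[Si](CC)(CC)O[C@H]1C=C[C@H]2[C@@](C)(C(=O)OC(C)(C)C)[C@@H](O[Si](C)(C)C(C)(C)C)CC[C@]2(C)[C@H]1C=O
F4 | step 10 | 8-tert-butyl 1-methyl (2E,6S,7R)-7-[(1E,3E)-4-acetoxybuta-1,3-dien-1-yl]-6-[(tert-butyldimethylsilyl)oxy]-3,7-dimethyloct-2-enedioate | CC(C)(C)OC(=O)[C@](C)(/C=C/C=C/OC(C)=O)[C@@H](O[Si](C)(C)C(C)(C)C)CC/C(C)=C/C(=O)OC
F5 | step 10 | 19-tert-butyl 11-methyl 8β-acetoxy-3β-[(tert-butyldimethylsilyl)oxy]-12,13,14,15,16,17-hexanorlabd-6-ene-11,19-dioate | CC(=O)O[C@H]1C=C[C@H]2[C@@](C)(C(=O)OC(C)(C)C)[C@@H](O[Si](C)(C)C(C)(C)C)CC[C@]2(C)[C@H]1C(=O)OC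
F6 | step 10 | 19-tert-butyl 11-methyl 8β-acetoxy-3β-[(tert-butyldimethylsilyl)oxy]-12,13,14,15,16,17-hexanorlabdane-11,19-dioate | CC(=O)O[C@H]1CC[C@H]2[C@@](C)(C(=O)OC(C)(C)C)[C@@H](O[Si](C)(C)C(C)(C)C)CC[C@]2(C)[C@H]1C(=O)OC
F7 | step 10 | 19-tert-butyl 11-methyl 3β-[(tert-butyldimethylsilyl)oxy]-8β-hydroxy-12,13,14,15,16,17-hexanorlabdane-11,19-dioate | O[C@H]1CC[C@H]2[C@@](C)(C(=O)OC(C)(C)C)[C@@H](O[Si](C)(C)C(C)(C)C)CC[C@]2(C)[C@H]1C(=O)OC
F8 | step 15 | tert-butyl 3β-[(tert-butyldimethylsilyl)oxy]-11-hydroxy-8β-[(triethylsilyl)oxy]-12-(trimethylsilyl)-13,14,15,16,17-pentanorlabdan-19-oate (C11 epimers) | CC[Si](CC)(CC)O[C@H]1CC[C@H]2[C@@](C)(C(=O)OC(C)(C)C)[C@@H](O[Si](C)(C)C(C)(C)C)CC[C@]2(C)[C@H]1C(O)C[Si](C)(C)C
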